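## Retrosynthetic overview

1. The 1,1-dioxo-1,4-thiazine ring is added last by oxidative annulation of hypotaurine onto naphthoquinone 16; the quinone comes from its dimethyl hydroquinone ether 15, and the seven-membered enol lactone of 15 from the formyl/carboxyl pair of 14.
2. Key disconnection: the methylcyclohexene ring (ring A) is opened at two bonds, benzylic quaternary carbon to the enol-bearing ring carbon and ring CH2 to the vinylic CH. This gives vinyl phthalide 9 (a masked 1-aryl-1-methylallyl cation) and prenal dienyl acetate 11, joined in a formal [3+3] annulation.
3. Enabling feature: ring A with its exocyclic O–CH=C unit conjugated to the ring C(CH3)=CH bond is the dienol ester of an α-cyclocitral-type aldehyde. This 1-oxy-3-methylbutadiene unit is nucleophilic at its terminal CH and at the carbon next to the enol CH, the two atoms that must bond to the ring CH2 and to the quaternary carbon. That quaternary carbon sits ortho to the lactone carboxyl on the naphthalene, which serves first as an internal leaving group (phthalide) and later as the lactone acyl group.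
4. The naphthalene core comes from a Diels–Alder reaction of an o-quinodimethane with an ynoate made from methyl propiolate and methyl vinyl ketone.
5. Ring order: dimethoxybenzene ring (purchased), second benzo ring (Diels–Alder), furanone (lactonisation), ring A (key step, furanone opened), oxepinone, quinone, thiazine dioxide.

Key step: step 6

Assumption: the antipode of the chiral acid that gives the (S)-configured quaternary carbon is found by screening; the E/Z geometry of 11, 12 and 13 has no consequence because the enol acetate is cleaved within step 6.

## Route

Step 1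
Reactants: 1 1,4-dimethoxy-2,3-dimethylbenzene
Product: 2 2,3-bis(bromomethyl)-1,4-dimethoxybenzene
Conditions: NBS (2.1 equiv), 2,2′-azobis(isobutyronitrile) (cat.), PhCF3, 85 °C
Reagents that add atoms: N-bromosuccinimide, O=C1CCC(=O)N1Br
Why: Wohl–Ziegler benzylic bromination; the radical chain in a non-polar solvent should favour the two benzylic methyl groups over ring bromination.

Step 2
Reactants: 3 methyl propiolate; 4 methyl vinyl ketone
Product: 5 methyl 4-hydroxy-4-methylhex-5-en-2-ynoate (racemic)
Conditions: LiN(SiMe3)2, THF, −78 °C; then 4, −78 °C; AcOH quench
Reagents that add atoms: none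
Why: 1,2-addition of a lithium acetylide to the enone carbonyl at low temperature; the racemic carbinol centre is acceptable because it is erased by ionisation in step 6.

Step 3
Reactants: 2 2,3-bis(bromomethyl)-1,4-dimethoxybenzene; 5 methyl 4-hydroxy-4-methylhex-5-en-2-ynoate
Product: 7 methyl 3-(2-hydroxybut-3-en-2-yl)-5,8-dimethoxy-1,4-dihydronaphthalene-2-carboxylate (racemic), via o-quinodimethane 6 (not isolated)
Conditions: NaI (4 equiv), DMF, 65 °C
Reagents that add atoms: none
Why: iodide-induced 1,4-elimination generates the o-quinodimethane, which should be trapped by the ynoate in a Diels–Alder reaction; the diene is symmetric, so no regiochemical question arises.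

Step 4
Reactants: 7 methyl 3-(2-hydroxybut-3-en-2-yl)-5,8-dimethoxy-1,4-dihydronaphthalene-2-carboxylate
Product: 9 5,8-dimethoxy-3-methyl-3-vinylnaphtho[2,3-c]furan-1(3H)-one (racemic), via naphthoate 8 (not isolated)
Conditions: 2,3-dichloro-5,6-dicyano-1,4-benzoquinone (1.1 equiv), PhMe, rt; then DBU (0.1 equiv), 50 °C
Reagents that add atoms: none
Why: dehydrogenative aromatisation of the 1,4-dihydronaphthalene, then lactonisation of the tertiary alcohol onto the ortho ester (phthalide formation, favoured by the gem-disubstitution).

Step 5
Reactants: 10 3-methylbut-2-enal (prenal)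
Product: 11 (E)-3-methylbuta-1,3-dien-1-yl acetate
Conditions: Ac2O, KOAc (cat.), 120 °C
Reagents that add atoms: acetic anhydride, CC(=O)OC(C)=O
Why: O-acetylation of the extended enolate formed by γ-deprotonation of the enal, the standard preparation of 1-acetoxy-1,3-dienes.

Step 6
Reactants: 9 5,8-dimethoxy-3-methyl-3-vinylnaphtho[2,3-c]furan-1(3H)-one; 11 (E)-3-methylbuta-1,3-dien-1-yl acetate
Product: 14 3-[(1S)-2-formyl-1,3-dimethylcyclohex-2-en-1-yl]-5,8-dimethoxynaphthalene-2-carboxylic acid, via triene acid 12 (not isolated), via enol acetate 13 (not isolated)
Conditions: 11 (3 equiv, slow addition), IDPi acid HN[P(=NSO2CF3)(O2R*)]2 with O2R* = 3,3′-bis[3,5-bis(trifluoromethyl)phenyl]-1,1′-binaphthalene-2,2′-diolate (5 mol%, antipode giving the 1S configuration of 14), CH2Cl2, −40 °C → rt; then K2CO3 (2 equiv), MeOH, 0 °C → rt; 1 M HCl work-up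
Reagents that add atoms: none
Why: Proposed new method: the chiral acid ionises the tertiary allylic, benzylic lactone C–O bond of 9 (the ortho carboxyl is the internal leaving group, so the stereocentre of racemic 9 is erased), the 1-aryl-1-methylallyl cation is attacked at its CH2 terminus by the terminal carbon of 11 and proton loss regenerates a dienyl acetate (12); the trisubstituted styrene of 12 is then re-ionised (by protonation or through the re-formed saturated lactone) to the tertiary benzylic cation, which is captured by the α-carbon of the enol acetate, and loss of the α-proton gives 13. The closest known reaction types are the Lewis-acid γ-alkylation of 1-oxy-1,3-dienes by allyl cations (head-to-tail terpene coupling), the acid cyclisation of citral enol acetate to α-cyclocitral enol acetate, and the capture of tertiary carbocations by tethered π-nucleophiles under confined chiral imidodiphosphorimidate acids, which creates quaternary stereocentres. The cyclohexene ring closes in a chair-like six-membered cation–olefin cyclisation that is exo with respect to the enol acetate C=C. The quaternary stereocentre is set in this ring closure by the confined chiral counter-anion, which is hydrogen-bonded to the ortho CO2H group and so should differentiate the two faces of the planar benzylic cation. The step needs attack at the unhindered allyl terminus (secured by the methyl and aryl groups on the other terminus), six- rather than four-membered closure (only the α-carbon of the dienyl acetate reaches the cation through a strain-free chair) and reaction of the diene in preference to the dimethoxynaphthalene ring (secured by excess 11 and low temperature). Methanolysis in the same flask then removes the acetyl activating group and should give the conjugated enal 14.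

Step 7
Reactants: 14 3-[(1S)-2-formyl-1,3-dimethylcyclohex-2-en-1-yl]-5,8-dimethoxynaphthalene-2-carboxylic acid
Product: 15 (S)-dienol lactone, dimethyl hydroquinone ether (seven-membered enol lactone between the carboxyl group and the dienol of the formyl group of 14)
Conditions: (COCl)2 (1.2 equiv), DMF (cat.), CH2Cl2, 0 °C; then Et3N (3 equiv), DMAP (cat.), 0 → 40 °C
Reagents that add atoms: none
Why: enol lactonisation by intramolecular O-acylation of the extended enolate of the enal with the acyl chloride (standard enol ester formation from enolisable aldehydes); C-acylation is blocked by the adjacent quaternary carbon, and γ-deprotonation places the ring double bond at C(CH3)=CH as in the target.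

Step 8
Reactants: 15 (S)-dienol lactone, dimethyl hydroquinone ether
Product: 16 (S)-dienol lactone naphthoquinone
Conditions: (NH4)2Ce(NO3)6 (2.5 equiv), MeCN/H2O, 0 °C, short reaction time
Reagents that add atoms: water, O
Why: oxidative demethylation of a 1,4-dimethoxynaphthalene to the 1,4-naphthoquinone; the dienol ester is much harder to oxidise than the dimethoxyarene and should survive.

Step 9
Reactants: 16 (S)-dienol lactone naphthoquinone; 17 hypotaurine (2-aminoethanesulfinic acid)
Product: 19 CNP0348176.1 (target, S), via sulfonyl hydroquinone 18 (not isolated)
Conditions: 17 (1.5 equiv), MeCN/EtOH/H2O, rt, open to air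
Reagents that add atoms: none
Why: known hypotaurine–quinone annulation. The sulfinate of zwitterionic hypotaurine should add to the quinone carbon β to the more electron-poor carbonyl (the one para to the lactone acyl group), giving 18. Air re-oxidation, intramolecular conjugate addition of the amine and a second oxidation then give the thiazine-dioxide-fused quinone with sulfur and nitrogen placed as in the target.

## Compound list

1 | 1,4-dimethoxy-2,3-dimethylbenzene | COc1ccc(OC)c(C)c1C | starting material
2 | 2,3-bis(bromomethyl)-1,4-dimethoxybenzene | COc1ccc(OC)c(CBr)c1CBr | intermediate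
3 | methyl propiolate | C#CC(=O)OC | starting material
4 | methyl vinyl ketone | CC(=O)C=C | starting material
5 | methyl 4-hydroxy-4-methylhex-5-en-2-ynoate (racemic) | COC(=O)C#CC(C)(O)C=C | intermediate
6 | 3,6-dimethoxy-o-quinodimethane (1,4-dimethoxy-5,6-dimethylidenecyclohexa-1,3-diene) | COC1=CC=C(OC)C(=C)C1=C | intermediate (not isolated)
7 | methyl 3-(2-hydroxybut-3-en-2-yl)-5,8-dimethoxy-1,4-dihydronaphthalene-2-carboxylate (racemic) | COC(=O)C1=C(C(C)(O)C=C)Cc2c(OC)ccc(OC)c2C1 | intermediate
8 | methyl 3-(2-hydroxybut-3-en-2-yl)-5,8-dimethoxynaphthalene-2-carboxylate (racemic) | COC(=O)c1cc2c(OC)ccc(OC)c2cc1C(C)(O)C=C | intermediate (not isolated)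
9 | 5,8-dimethoxy-3-methyl-3-vinylnaphtho[2,3-c]furan-1(3H)-one (racemic) | C=CC1(C)OC(=O)c2cc3c(OC)ccc(OC)c3cc21 | intermediate
10 | 3-methylbut-2-enal (prenal) | CC(C)=CC=O | starting material
11 | (E)-3-methylbuta-1,3-dien-1-yl acetate | CC(=O)O/C=C/C(C)=C | intermediate
12 | 3-(8-acetoxy-6-methylocta-2,5,7-trien-2-yl)-5,8-dimethoxynaphthalene-2-carboxylic acid (alkene geometries not defined) | CC(=O)OC=CC(C)=CCC=C(C)c1cc2c(OC)ccc(OC)c2cc1C(=O)O | intermediate (not isolated)
13 | 3-[(1S)-2-(acetoxymethylidene)-1,3-dimethylcyclohex-3-en-1-yl]-5,8-dimethoxynaphthalene-2-carboxylic acid | CC(=O)OC=C1C(C)=CCC[C@@]1(C)c1cc2c(OC)ccc(OC)c2cc1C(=O)O | intermediate (not isolated)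
14 | 3-[(1S)-2-formyl-1,3-dimethylcyclohex-2-en-1-yl]-5,8-dimethoxynaphthalene-2-carboxylic acid | CC1=C(C=O)[C@@](C)(CCC1)c1cc2c(OC)ccc(OC)c2cc1C(=O)O | intermediate
15 | (S)-dienol lactone, dimethyl hydroquinone ether (dimethoxynaphthalene fused to the oxepinone enol lactone and the methylcyclohexene ring) | CC1=CCC[C@]2(C)C1=COC(=O)c1cc3c(OC)ccc(OC)c3cc12 | intermediate
16 | (S)-dienol lactone naphthoquinone | CC1=CCC[C@]2(C)C1=COC(=O)c1cc3c(cc12)C(=O)C=CC3=O | intermediate
17 | hypotaurine (2-aminoethanesulfinic acid) | NCCS(=O)O | starting material
18 | (S)-(2-aminoethyl)sulfonyl hydroquinone (sulfonyl group on the ring carbon next to the C–OH that lies para to the quaternary-carbon-bearing position) | CC1=CCC[C@]2(C)C1=COC(=O)c1cc3c(O)c(S(=O)(=O)CCN)cc(O)c3cc12 | intermediate (not isolated)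
19 | CNP0348176.1, (S) | CC1=CCC[C@]2(C)C1=COC(=O)c1cc3c(cc12)C(=O)C1=C(C3=O)S(=O)(=O)CCN1 | target

## Step count and risks

Total step count: 9. Longest linear sequence: 7 steps (steps 1, 3, 4, 6, 7, 8, 9 from compound 1; equally steps 2, 3, 4, 6, 7, 8, 9 from compounds 3 and 4).

Steps most likely to fail:

1. Step 6 (proposed new method). Possible failures are weak facial discrimination in the ring closure, cationic oligomerisation of 11, Friedel–Crafts alkylation of the electron-rich naphthalene ring, or stalling at the re-lactonised open-chain stage. Fallback (sets out from 9 and 11, returns at 14): the two bond formations are run separately with known chemistry and the enantiomer is obtained by resolution. Compounds 9 and 11 with Me3SiOSO2CF3 (0.2 equiv) in CH2Cl2 at −60 °C (Lewis-acid allylation of a 1-oxy-diene at its terminal carbon) should give 12, which is isolated. Treatment of 12 with 85% H3PO4 or BF3·OEt2 at 0 °C (the known cyclisation of citral enol acetate) should give the racemic enol-acetate acid F1. K2CO3 in MeOH should convert it into the racemic enal acid F2. Classical resolution through the 1-phenylethylammonium salt of the (S)-acid F3 (fractional crystallisation; the amine antipode is chosen by screening) and acidification with HCl should return 14.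

2. Step 9. Possible failures are amine-first conjugate addition, which would give the regioisomeric thiazine, and aminolysis of the enol lactone by the free amine. Fallback (sets out from 16 and 17, returns at 18): the amine is masked so that only sulfur can add first. Hypotaurine 17 with Boc2O and NaOH in dioxane/H2O, then careful acidification, should give 2-[(tert-butoxycarbonyl)amino]ethanesulfinic acid F4. Conjugate addition of F4 to 16 in MeCN/H2O at rt (known sulfinic acid addition to quinones) should give the Boc-protected sulfonyl hydroquinone F5. CF3CO2H in CH2Cl2 at 0 °C then liberates the amine to give 18, which is neutralised and air-oxidised to 19 as in step 9.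

3. Step 7. Possible failures are intermolecular acylation (anhydride or oligomer formation) or decomposition of the acyl chloride in competition with closure of the seven-membered ring next to the quaternary carbon. Fallback (sets out from 14, returns at 15): acid-catalysed dehydrative enol lactonisation with TsOH·H2O (cat.) in PhMe at reflux with azeotropic removal of water. The carboxyl group adds to the formyl group to give the cyclic hydroxy lactone (pseudo-acid form of 14) F6, which loses water through the acyloxy-allyl cation and γ-proton loss to give 15.

Further compounds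
F1 | step 6 | racemic 3-[2-(acetoxymethylidene)-1,3-dimethylcyclohex-3-en-1-yl]-5,8-dimethoxynaphthalene-2-carboxylic acid | CC(=O)OC=C1C(C)=CCCC1(C)c1cc2c(OC)ccc(OC)c2cc1C(=O)O
F2 | step 6 | racemic 3-(2-formyl-1,3-dimethylcyclohex-2-en-1-yl)-5,8-dimethoxynaphthalene-2-carboxylic acid | CC1=C(C=O)C(C)(CCC1)c1cc2c(OC)ccc(OC)c2cc1C(=O)O
F3 | step 6 | 1-phenylethylammonium salt of (S)-acid 14 (single amine enantiomer, its hand not drawn) | CC1=C(C=O)[C@@](C)(CCC1)c1cc2c(OC)ccc(OC)c2cc1C(=O)[O-].CC([NH3+])c1ccccc1
F4 | step 9 | 2-[(tert-butoxycarbonyl)amino]ethanesulfinic acid | CC(C)(C)OC(=O)NCCS(=O)O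
F5 | step 9 | (S)-Boc-protected (2-aminoethyl)sulfonyl hydroquinone | CC1=CCC[C@]2(C)C1=COC(=O)c1cc3c(O)c(S(=O)(=O)CCNC(=O)OC(C)(C)C)cc(O)c3cc12
F6 | step 7 | cyclic hydroxy lactone (pseudo-acid form of 14, carbinol centre undefined) | CC1=C2C(O)OC(=O)c3cc4c(OC)ccc(OC)c4cc3[C@]2(C)CCC1
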